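**Plan**
- Retrosynthesis: once the aryl ethers are unmasked, ring B of the 1-aryl-1,2-dihydronaphthalene is cut at C2–C3 and at C1–C8a. This leaves two 4-hydroxychalcone halves: a vanillin-derived one (ring A, C4, C3) and a 4-hydroxybenzaldehyde-derived one (aryl, C1, C2).
- Enabling feature: the C7 hydroxyl of ring A and the 4-hydroxyl of the C1 aryl each lie para to a chain ending in an aroyl ketone (C4=C3–CO and C1–C2–CO), so C3 and C2 are the spin-bearing alpha carbons of two phenoxyl radicals. The C6 oxygen is para to C8a, which makes C8a the nucleophile for the quinone methide carbon C1.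
- Reinforcement: the aroyl groups on neighbouring C2 and C3 each carry an ortho oxygen. Joining these two oxygens by a propane-1,3-diyl bridge makes the coupling of the unlike halves intramolecular and masks the hydroxyls that would divert a chalcone to a flavanone or aurone.
- Forward order: bridge two paeonol units, attach the two aryl arms by successive Claisen–Schmidt condensations, oxidise with FeCl3 (C2–C3 closes a temporary 13-membered bridge ring, then C1–C8a closes ring B), resolve, cleave all ethers (the bridge ring opens again).
- Stereochemistry: trans C1/C2 from the ring closure and from equilibration at the enolisable C2; absolute configuration (1R,2S) by chromatography on a chiral phase, C1 being fixed once formed.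

Key step: step 4

Remark: locants refer to the dihydronaphthalene core (C1 = CH-aryl, C2 = CH-aroyl, C3 = C-aroyl, C4 = CH, ring A = C4a to C8a). Read this way the target SMILES is (1R,2S) with the C1 aryl and C2 aroyl groups trans. A racemate is written as its two enantiomers joined by a dot.

**Step 1**
Reactants: 1 paeonol (2 equiv); 2 1,3-dibromopropane
Product: 3 1,3-bis(2-acetyl-5-methoxyphenoxy)propane
Conditions: K2CO3, KI (cat.), DMF, 80 °C
Reagents that add atoms: none
Why: Williamson etherification, in which the carbonate frees the chelated ortho-phenoxide of 1 and this displaces both primary bromides of 2 by SN2, installing the three-carbon bridge that later holds the two halves together and protects both ortho oxygens.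

**Step 2**
Reactants: 3 bridged bis-acetophenone (3 equiv); 4 vanillin
Product: 5 bridged mono-chalcone carrying one (E)-3-(4-hydroxy-3-methoxyphenyl)propenoyl arm and one remaining acetyl group
Conditions: HCl (gas), EtOH, 0 °C to rt
Reagents that add atoms: none
Why: Acid-catalysed Claisen–Schmidt (crossed aldol) condensation, which tolerates the free phenol of 4 and dehydrates to the conjugated (E)-enone, while the excess of symmetric, recoverable 3 should hold the reaction at the mono-chalcone.

**Step 3**
Reactants: 5 bridged mono-chalcone; 6 4-hydroxybenzaldehyde (1.5 equiv)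
Product: 7 bridged (E,E)-bis-chalcone with one 4-hydroxy-3-methoxycinnamoyl arm and one 4-hydroxycinnamoyl arm
Conditions: HCl (gas), EtOH, 0 °C to rt
Reagents that add atoms: none
Why: A second acid-catalysed Claisen–Schmidt condensation at the remaining acetyl group, under which the first enone and all aryl ethers are inert, should give the unsymmetrical bis-chalcone whose only free hydroxyls are the two to be oxidised.

**Step 4**
Reactants: 7 bridged (E,E)-bis-chalcone
Product: 11 racemic trans bridged 1-aryl-1,2-dihydronaphthalene, via bis(phenoxyl) diradical 8 (not isolated), via bridged bis(quinone methide) 9 (not isolated), via quinone methide enone 10 (not isolated)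
Conditions: FeCl3·6H2O (2.2 equiv, slow addition), acetone/H2O 9:1, 1 mM, rt, Ar, dark
Reagents that add atoms: none
Why: Proposed new method: FeCl3·6H2O (trivalent iron) removes one electron from each free phenol of 7 to give diradical 8, whose spin is shared with the two carbons alpha to the ketones, and their head-to-head recombination forms C2–C3 and closes the 13-membered bridge ring of bis(quinone methide) 9. The guaiacyl-derived quinone methide of 9 then loses its acidic alpha proton and re-aromatises to aryl enone 10 (C3=C4), whose ring carbon para to the methoxy group adds to the surviving quinone methide carbon in a 6-exo-trig Friedel–Crafts closure of ring B (C1–C8a), promoted by the HCl and iron chlorides present. The closest known reaction type is the FeCl3-mediated 8–8 oxidative dimerisation of 4-hydroxycinnamate esters to 1-aryl-1,2-dihydronaphthalenes; untested are the chalcone substrate class, the pairing of two different phenols and the macrocyclic setting. The step needs cross- and site-selectivity, and the bridge supplies both: the unlike halves sit in one molecule and alpha,alpha-coupling gives the smallest possible ring (13 atoms against 17 or 19 for alpha-to-ring or alpha-to-oxygen modes), while high dilution disfavours intermolecular coupling. The direction of ring closure is set by the methoxy group, since only ring A has a donor para to the attacking carbon, whereas the 4-oxyphenyl ring of the other half has none. C1 is created in the ring closure with its aryl group anti to the C2 aroyl group, and C2, being alpha to a ketone, equilibrates in the acidic medium to the same trans arrangement; neither centre is controlled in the absolute sense, so 11 should form as a racemate.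

**Step 5**
Reactants: 11 racemic trans bridged dihydronaphthalene
Product: 12 (1R,2S)-enantiomer of the bridged dihydronaphthalene
Conditions: preparative HPLC, amylose tris(3,5-dimethylphenylcarbamate) on silica, n-hexane/EtOH, rt
Reagents that add atoms: none
Why: Resolution by chromatography on a polysaccharide chiral stationary phase, for which the two free phenols and two ketones offer hydrogen-bonding handles; no bond is made or broken, C1 cannot epimerise, and the (1R,2S) fraction is to be identified by comparing its electronic circular dichroism with the calculated spectrum.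

**Step 6**
Reactants: 12 (1R,2S)-bridged dihydronaphthalene
Product: 13 target, [(1R,2S)-6,7-dihydroxy-1-(4-hydroxyphenyl)-1,2-dihydronaphthalene-2,3-diyl]bis[(2,4-dihydroxyphenyl)methanone]
Conditions: BBr3 (excess), CH2Cl2, −78 °C to rt, Ar; then H2O, 0 °C
Reagents that add atoms: none
Why: Exhaustive Lewis-acid ether cleavage of the kind established for polymethoxychalcones, in which BBr3 complexes each ether oxygen and bromide attacks the methyl or primary methylene carbon (fastest at the two ketone-chelated bridge oxygens); C1 is untouched and C2 can only settle in the more stable trans arrangement.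

**Compound list**
1 | paeonol, 1-(2-hydroxy-4-methoxyphenyl)ethanone | CC(=O)c1ccc(OC)cc1O | starting material
2 | 1,3-dibromopropane | BrCCCBr | starting material
3 | 1,3-bis(2-acetyl-5-methoxyphenoxy)propane (bridged bis-acetophenone) | CC(=O)c1ccc(OC)cc1OCCCOc1cc(OC)ccc1C(C)=O | intermediate
4 | vanillin, 4-hydroxy-3-methoxybenzaldehyde | COc1cc(C=O)ccc1O | starting material
5 | bridged mono-chalcone, (E)-1-{2-[3-(2-acetyl-5-methoxyphenoxy)propoxy]-4-methoxyphenyl}-3-(4-hydroxy-3-methoxyphenyl)prop-2-en-1-one | CC(=O)c1ccc(OC)cc1OCCCOc1cc(OC)ccc1C(=O)/C=C/c1ccc(O)c(OC)c1 | intermediate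
6 | 4-hydroxybenzaldehyde | O=Cc1ccc(O)cc1 | starting material
7 | bridged (E,E)-bis-chalcone: two 4-methoxyphenyl ketone rings linked through their ortho oxygens by O-(CH2)3-O, one carrying a 3-(4-hydroxy-3-methoxyphenyl)propenoyl arm, the other a 3-(4-hydroxyphenyl)propenoyl arm | COc1ccc(C(=O)/C=C/c2ccc(O)cc2)c(OCCCOc2cc(OC)ccc2C(=O)/C=C/c2ccc(O)c(OC)c2)c1 | intermediate
8 | bis(phenoxyl) diradical of 7 (not isolated) | COc1ccc(C(=O)/C=C/c2ccc([O])cc2)c(OCCCOc2cc(OC)ccc2C(=O)/C=C/c2ccc([O])c(OC)c2)c1 | intermediate
9 | bridged bis(quinone methide) with the new C2–C3 bond in a 13-membered ring; mixture of diastereomers and quinone methide geometries (not isolated) | COc1ccc2c(c1)OCCCOc1cc(OC)ccc1C(=O)C(C=C1C=CC(=O)C=C1)C(C=C1C=CC(=O)C(OC)=C1)C2=O | intermediate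
10 | bridged quinone methide enone: guaiacyl half re-aromatised to the (E)-aryl enone, 4-oxo-cyclohexadienylidene half retained, racemic at C2 (not isolated) | COc1ccc2c(c1)OCCCOc1cc(OC)ccc1C(=O)C(C=C1C=CC(=O)C=C1)/C(=C\c1ccc(O)c(OC)c1)C2=O | intermediate
11 | racemic trans bridged dihydronaphthalene: 7-hydroxy-1-(4-hydroxyphenyl)-6-methoxy-1,2-dihydronaphthalene whose C2 and C3 carry 4-methoxybenzoyl groups joined through their ortho oxygens by O-(CH2)3-O; (1R,2S) and (1S,2R) | O=C1C2=Cc3cc(OC)c(O)cc3[C@@H](c3ccc(O)cc3)[C@@H]2C(=O)c2ccc(OC)cc2OCCCOc2cc(OC)ccc21.O=C1C2=Cc3cc(OC)c(O)cc3[C@H](c3ccc(O)cc3)[C@H]2C(=O)c2ccc(OC)cc2OCCCOc2cc(OC)ccc21 | intermediate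
12 | (1R,2S)-enantiomer of 11 | O=C1C2=Cc3cc(OC)c(O)cc3[C@@H](c3ccc(O)cc3)[C@@H]2C(=O)c2ccc(OC)cc2OCCCOc2cc(OC)ccc21 | intermediate
13 | [(1R,2S)-6,7-dihydroxy-1-(4-hydroxyphenyl)-1,2-dihydronaphthalene-2,3-diyl]bis[(2,4-dihydroxyphenyl)methanone] | O=C(C1=Cc2cc(O)c(O)cc2[C@@H](c2ccc(O)cc2)[C@@H]1C(=O)c1ccc(O)cc1O)c1ccc(O)cc1O | target

**Step count**
Total steps: 6. Longest linear sequence: 6 (1 and 2 to 3, 5, 7, 11, 12, 13).

**Steps most likely to fail**

Step 4 (the step labelled as a proposed new method). Intermolecular phenoxyl coupling and oligomerisation may outrun the macrocyclising alpha,alpha-recombination. Oxidation may stall at the less easily oxidised 4-hydroxyphenyl half. The product phenols may be oxidised further, towards aromatisation of ring B. Both quinone methides may also tautomerise before ring closure, although the resulting diene should re-enter under the acid present.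

The fallback uses only known polar reaction types, sets out from 1 and returns to the route at 13. O-Methylation of 1 (MeI, K2CO3, acetone) gives 2,4-dimethoxyacetophenone F1. Oxidative dimerisation of its lithium enolate (LiN(iPr)2, THF, −78 °C, then CuCl2 in DMF) gives 1,4-bis(2,4-dimethoxyphenyl)butane-1,4-dione F2. Aldol condensation at one methylene with 4 (piperidine, AcOH, toluene, reflux) gives the mono-arylidene diketone F3. A second condensation with 6 gives the (E,E)-bis-arylidene diketone F4, the open-chain tautomer of the coupled intermediate. CF3SO3H in CH2Cl2 then closes ring B by the Friedel–Crafts cyclisation known for dibenzylidenesuccinates: the methoxy-activated ring attacks the protonated 4-hydroxybenzylidene enone to give the racemic trans pentamethyl ether F5. Resolution on the chiral phase of step 5 gives the (1R,2S)-pentamethyl ether F6, and BBr3 as in step 6 converts it into 13.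

Step 6. The two para-methoxy groups on the aroyl rings may cleave incompletely. Prolonged acid exposure and aerobic work-up may degrade the dihydronaphthalene and the catechol. Partially dealkylated congeners may stay inseparable from the free heptaphenol.

The fallback changes from direct isolation to capture and release, sets out from 12 and returns at 13. After the BBr3 treatment and a methanol quench, the crude polyphenol is acetylated without isolation (Ac2O, pyridine, 4-(dimethylamino)pyridine) to the heptaacetate F7. This is air-stable and separable on silica from under-cleaved material, which can be resubmitted. Acid methanolysis (HCl in MeOH, Ar, rt) then releases 13.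

Step 5. Enantiomer discrimination on the chiral phase may be insufficient, or slowly interconverting conformers of the 13-membered ring may broaden the peaks.

The fallback replaces chromatographic resolution by covalent diastereomer formation, sets out from 11 and returns at 12. Acylation of both phenols with (1S)-camphanic chloride (Et3N, 4-(dimethylamino)pyridine, CH2Cl2) gives the bis-camphanate of the (1R,2S) core F8 and the bis-camphanate of the (1S,2R) core F9. These should be separable by ordinary chromatography or crystallisation. Methanolysis of F8 (K2CO3, MeOH, 0 °C, Ar) returns 12.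

**Further compounds**
F1 | step 4 | 2,4-dimethoxyacetophenone | CC(=O)c1ccc(OC)cc1OC
F2 | step 4 | 1,4-bis(2,4-dimethoxyphenyl)butane-1,4-dione | COc1ccc(C(=O)CCC(=O)c2ccc(OC)cc2OC)c(OC)c1
F3 | step 4 | (E)-2-(4-hydroxy-3-methoxybenzylidene)-1,4-bis(2,4-dimethoxyphenyl)butane-1,4-dione | COc1ccc(C(=O)C/C(=C\c2ccc(O)c(OC)c2)C(=O)c2ccc(OC)cc2OC)c(OC)c1
F4 | step 4 | (E,E)-2-(4-hydroxy-3-methoxybenzylidene)-3-(4-hydroxybenzylidene)-1,4-bis(2,4-dimethoxyphenyl)butane-1,4-dione | COc1ccc(C(=O)C(=C/c2ccc(O)cc2)/C(=C\c2ccc(O)c(OC)c2)C(=O)c2ccc(OC)cc2OC)c(OC)c1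
F5 | step 4 | racemic trans [7-hydroxy-1-(4-hydroxyphenyl)-6-methoxy-1,2-dihydronaphthalene-2,3-diyl]bis[(2,4-dimethoxyphenyl)methanone] | O=C(C1=Cc2cc(OC)c(O)cc2[C@@H](c2ccc(O)cc2)[C@@H]1C(=O)c1ccc(OC)cc1OC)c1ccc(OC)cc1OC.O=C(C1=Cc2cc(OC)c(O)cc2[C@H](c2ccc(O)cc2)[C@H]1C(=O)c1ccc(OC)cc1OC)c1ccc(OC)cc1OC
F6 | step 4 | (1R,2S)-enantiomer of F5 | O=C(C1=Cc2cc(OC)c(O)cc2[C@@H](c2ccc(O)cc2)[C@@H]1C(=O)c1ccc(OC)cc1OC)c1ccc(OC)cc1OC
F7 | step 6 | heptaacetate of 13 | O=C(C1=Cc2cc(OC(C)=O)c(OC(C)=O)cc2[C@@H](c2ccc(OC(C)=O)cc2)[C@@H]1C(=O)c1ccc(OC(C)=O)cc1OC(C)=O)c1ccc(OC(C)=O)cc1OC(C)=O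
F8 | step 5 | bis[(1S)-camphanate] of the (1R,2S)-enantiomer 12 (esters at the C7 and aryl 4-hydroxyls) | O=C1C2=Cc3cc(OC)c(OC(=O)[C@@]45CC[C@@](C)(C(=O)O4)C5(C)C)cc3[C@@H](c3ccc(OC(=O)[C@@]45CC[C@@](C)(C(=O)O4)C5(C)C)cc3)[C@@H]2C(=O)c2ccc(OC)cc2OCCCOc2cc(OC)ccc21
F9 | step 5 | bis[(1S)-camphanate] of the (1S,2R)-enantiomer of 12 | O=C1C2=Cc3cc(OC)c(OC(=O)[C@@]45CC[C@@](C)(C(=O)O4)C5(C)C)cc3[C@H](c3ccc(OC(=O)[C@@]45CC[C@@](C)(C(=O)O4)C5(C)C)cc3)[C@H]2C(=O)c2ccc(OC)cc2OCCCOc2cc(OC)ccc21
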